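**Retrosynthetic overview**

1. Target ⇐ phenol desilylation ⇐ C2–C3 bond: the five-membered ring is closed last, by intramolecular aldol addition of a 1,4-diketone held trans on the cycloheptene (acetyl on C8a, isobutyryl on C3a), with the C1 ketone reduced in the same flask.
2. Enabling feature: the cis-1,3-diol of the five-membered ring, C1(OH)–C2H2–C3(OH)(i-Pr), is an aldol retron, and C8a is quaternary, so a C1 ketone can enolise only toward C2; the C8a methyl group and C3a–H then steer both new carbinol centres.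
3. Diketone ⇐ Tsuji–Wacker oxidation of a C8a vinyl group ⇐ seven-membered ring (formed first) by ring-closing metathesis at C6=C7 of an acyclic triene.
4. Triene ⇐ dianionic Ireland–Claisen rearrangement of a (2E)-3-methylhexa-2,5-dienyl β-hydroxy ester, which sets C3a and the quaternary C8a in one event from the C4 carbinol.
5. C4 is the one bought stereocentre (ethyl (R)-4-chloro-3-hydroxybutanoate); the 4-silyloxybenzoate of the target is installed early and serves as the protecting group of C4–OH.

Key step: step 11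

Remark: locants are those of the azulene skeleton of the target (five-membered ring C1, C2, C3, C3a, C8a; seven-membered ring C3a, C4 to C8, C8a); pent-1-en-4-yne, ethyl (R)-4-chloro-3-hydroxybutanoate and 4-hydroxybenzoic acid are taken as the commercial starting materials.

**Step 1**
Reactants: 1 pent-1-en-4-yne
Product: 2 (2E)-3-methylhexa-2,5-dien-1-ol
Conditions: AlMe3 (2 equiv), Cp2ZrCl2 (0.2 equiv), CH2Cl2, 0 °C → rt; n-BuLi, THF, −78 °C; (CH2O)n, rt; aq. HCl
Reagents that add atoms: trimethylaluminium, C[Al](C)C; formaldehyde (as paraformaldehyde), C=O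
Why: Zirconium-catalysed Negishi carboalumination adds CH3–Al syn across the terminal alkyne only, and the alkenyl aluminate is hydroxymethylated with retention, so the allyl group ends trans to CH2OH ((E)-alkene) while the isolated vinyl group stays untouched.

**Step 2**
Reactants: 3 ethyl (3R)-4-chloro-3-hydroxybutanoate
Product: 4 ethyl 2-[(2R)-oxiran-2-yl]acetate
Conditions: Ag2O (1.1 equiv), MeCN, 60 °C, dark
Reagents that add atoms: none
Why: Silver-assisted intramolecular Williamson closure of the chlorohydrin under non-basic conditions should avoid isomerisation of the epoxy ester to the 4-hydroxycrotonate; the C–O bond at the stereocentre is not touched.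

**Step 3**
Reactants: 4 ethyl 2-[(2R)-oxiran-2-yl]acetate
Product: 5 ethyl (3S)-3-hydroxy-5-methylhex-5-enoate
Conditions: CH2=C(CH3)MgBr (1.5 equiv), CuI (10 mol%), THF, −40 → −20 °C; aq. NH4Cl
Reagents that add atoms: isopropenylmagnesium bromide, CC(=C)[Mg]Br
Why: Copper-catalysed Grignard opening of the terminal epoxide at CH2 (SN2) should outrun addition to the ester at −40 °C; the carbinol centre (later C4) is retained and becomes (S) only through the change in substituent priorities.

**Step 4**
Reactants: 5 ethyl (3S)-3-hydroxy-5-methylhex-5-enoate; 2 (2E)-3-methylhexa-2,5-dien-1-ol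
Product: 6 (2E)-3-methylhexa-2,5-dien-1-yl (3S)-3-hydroxy-5-methylhex-5-enoate
Conditions: 2 (1.5 equiv), Ti(OEt)4 (20 mol%), toluene, 100 °C, ethanol distilled off
Reagents that add atoms: none
Why: Titanate-mediated transesterification is neutral, tolerates the free β-hydroxyl group and the alkenes, and is driven by removal of ethanol.

**Step 5**
Reactants: 6 (2E)-3-methylhexa-2,5-dien-1-yl (3S)-3-hydroxy-5-methylhex-5-enoate
Product: 7 (2S,3S)-3-hydroxy-5-methyl-2-[(3S)-3-methylhexa-1,5-dien-3-yl]hex-5-enoic acid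
Conditions: LDA (2.3 equiv), THF, −78 °C; warm to 50 °C; aq. HCl
Reagents that add atoms: none
Why: Dianionic Ireland–Claisen rearrangement: the lithium chelate between alkoxide and enolate oxygen fixes the enolate geometry and shields one face (the sense of the Fráter–Seebach alkylation, C3a anti to the C4 carbinol), and the chair transition state with the (E)-alkene places the allyl group equatorial and so sets the quaternary C8a, both centres being relayed from C4.

**Step 6**
Reactants: 8 4-hydroxybenzoic acid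
Product: 9 tert-butyldimethylsilyl 4-[(tert-butyldimethylsilyl)oxy]benzoate
Conditions: TBSCl (2.3 equiv), imidazole (4 equiv), DMF, rt
Reagents that add atoms: tert-butyldimethylsilyl chloride, CC(C)(C)[Si](C)(C)Cl
Why: Silylation of phenol and acid gives a silyl ester that can be turned into the acid chloride under neutral conditions without loss of the aryl silyl ether.

**Step 7**
Reactants: 9 tert-butyldimethylsilyl 4-[(tert-butyldimethylsilyl)oxy]benzoate; 7 (2S,3S)-3-hydroxy-5-methyl-2-[(3S)-3-methylhexa-1,5-dien-3-yl]hex-5-enoic acid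
Product: 11 (2S,3S)-3-({4-[(tert-butyldimethylsilyl)oxy]benzoyl}oxy)-5-methyl-2-[(3S)-3-methylhexa-1,5-dien-3-yl]hex-5-enoic acid, via 4-[(tert-butyldimethylsilyl)oxy]benzoyl chloride 10 (not isolated)
Conditions: 9 (1.3 equiv), (COCl)2, DMF (cat.), CH2Cl2, 0 °C → rt, evaporate; then 7, pyridine, DMAP (cat.), CH2Cl2, 0 °C → rt; aq. work-up
Reagents that add atoms: none
Why: Oxalyl chloride/DMF converts the silyl ester into the acid chloride, which acylates the C4 hydroxyl under DMAP catalysis (a mixed anhydride formed at the carboxyl group can pass its aroyl group to the β-oxygen through a six-membered transition state), so the ester of the target doubles as the protecting group.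

**Step 8**
Reactants: 11 (2S,3S)-3-({4-[(tert-butyldimethylsilyl)oxy]benzoyl}oxy)-5-methyl-2-[(3S)-3-methylhexa-1,5-dien-3-yl]hex-5-enoic acid
Product: 13 (4S,5S)-2,7-dimethyl-5-[(3S)-3-methylhexa-1,5-dien-3-yl]-6-oxooct-1-en-4-yl 4-[(tert-butyldimethylsilyl)oxy]benzoate, via acyl chloride 12 (not isolated)
Conditions: (COCl)2, DMF (cat.), CH2Cl2, rt, evaporate; then i-PrMgCl (1.1 equiv), Fe(acac)3 (3 mol%), THF, −78 °C
Reagents that add atoms: isopropylmagnesium chloride, CC(C)[Mg]Cl
Why: Iron-catalysed acylation of the Grignard reagent by the acid chloride is complete within minutes at −78 °C, stops at the ketone and should spare the aryl ester, the silyl ether, the alkenes and the C3a–H.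

**Step 9**
Reactants: 13 (4S,5S)-2,7-dimethyl-5-[(3S)-3-methylhexa-1,5-dien-3-yl]-6-oxooct-1-en-4-yl 4-[(tert-butyldimethylsilyl)oxy]benzoate
Product: 14 (1S,6S,7S)-6-ethenyl-3,6-dimethyl-7-(2-methylpropanoyl)cyclohept-3-en-1-yl 4-[(tert-butyldimethylsilyl)oxy]benzoate
Conditions: second-generation Grubbs catalyst (H2IMes)(PCy3)Cl2Ru=CHPh (5 mol%), CH2Cl2 (5 mM), 40 °C
Reagents that add atoms: none
Why: Ring-closing metathesis: the carbene forms at the unhindered allyl group and closes onto the 1,1-disubstituted alkene to give the trisubstituted cycloheptene, while the vinyl group on the quaternary carbon is too hindered to initiate and can only form a four-membered ring with the allyl group.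

**Step 10**
Reactants: 14 (1S,6S,7S)-6-ethenyl-3,6-dimethyl-7-(2-methylpropanoyl)cyclohept-3-en-1-yl 4-[(tert-butyldimethylsilyl)oxy]benzoate
Product: 15 (1S,6R,7S)-6-acetyl-3,6-dimethyl-7-(2-methylpropanoyl)cyclohept-3-en-1-yl 4-[(tert-butyldimethylsilyl)oxy]benzoate
Conditions: PdCl2 (10 mol%), CuCl (1 equiv), O2 (1 atm), DMF/H2O 7:1, rt
Reagents that add atoms: water, O
Why: Tsuji–Wacker oxidation: Markovnikov hydroxypalladation of the only monosubstituted alkene gives the methyl ketone, and the trisubstituted ring alkene is inert.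

**Step 11**
Reactants: 15 (1S,6R,7S)-6-acetyl-3,6-dimethyl-7-(2-methylpropanoyl)cyclohept-3-en-1-yl 4-[(tert-butyldimethylsilyl)oxy]benzoate
Product: 17 (1R,3R,3aS,4S,8aR)-1,3-dihydroxy-6,8a-dimethyl-3-(propan-2-yl)-1,2,3,3a,4,5,8,8a-octahydroazulen-4-yl 4-[(tert-butyldimethylsilyl)oxy]benzoate, via aldol hydroxy ketone 16 (not isolated)
Conditions: TiCl4 (2.2 equiv), n-Bu3N (1.3 equiv), CH2Cl2, −78 °C, 2 h; then BH3·pyridine (1.5 equiv), −78 °C, 2 h; MeOH, pH 7 buffer, −78 °C → rt
Reagents that add atoms: none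
Why: TiCl4/n-Bu3N enolises only the acetyl CH3 (the C1 ketone has no other α-hydrogen, the C3 ketone only two hindered methine hydrogens), the trichlorotitanium enolate adds through C2 to the TiCl4-activated isobutyryl carbonyl C3, and borane–pyridine then reduces the titanium-bound cyclopentanone in the same flask; the closest known reaction types are the titanium-mediated crossed aldol addition of ketone enolates to ketones, the closure of 1,4-diketones to 3-hydroxycyclopentanones and the TiCl4/borane–pyridine reduction of β-hydroxy ketones. The five-membered ring closes in the 5-(enolendo)-exo-trig mode common to all 1,4-diketone aldol closures, and the ring fusion comes out trans because the two acyl groups already stand trans-diequatorial on the cycloheptene. C3 is set by substrate control: in the closing conformer the isopropyl group turns away from the angular C8a methyl group (1,3-syn on the new ring), and the hydroxyl therefore ends cis to the C8a methyl group. C1 is set by the angular methyl group and the bulky C3 titanium alkoxide, which occupy the same face, so hydride enters anti to both and the C1 hydroxyl ends cis to the C3 hydroxyl. The step needs site-selective enolisation (enolisation at C3a would expel the β-aroyloxy group) and an aldolate that neither dehydrates nor passes on the ester; the constitution of the diketone secures the first, and the weakly nucleophilic, covalent titanium aldolate held at −78 °C until it is reduced secures the second.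

**Step 12**
Reactants: 17 (1R,3R,3aS,4S,8aR)-1,3-dihydroxy-6,8a-dimethyl-3-(propan-2-yl)-1,2,3,3a,4,5,8,8a-octahydroazulen-4-yl 4-[(tert-butyldimethylsilyl)oxy]benzoate
Product: 18 (1R,3R,3aS,4S,8aR)-1,3-dihydroxy-6,8a-dimethyl-3-(propan-2-yl)-1,2,3,3a,4,5,8,8a-octahydroazulen-4-yl 4-hydroxybenzoate
Conditions: Bu4NF (1.1 equiv), AcOH (1.2 equiv), THF, 0 °C
Reagents that add atoms: none
Why: Fluoride cleaves the aryl silyl ether within minutes, and the acetic acid buffer keeps phenoxide and alkoxides protonated so that the ester should neither migrate to the C3 hydroxyl nor be cleaved.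

**Compound list**

1 | pent-1-en-4-yne | C=CCC#C | starting material
2 | (2E)-3-methylhexa-2,5-dien-1-ol | C=CC/C(C)=C/CO | intermediate
3 | ethyl (3R)-4-chloro-3-hydroxybutanoate | CCOC(=O)C[C@@H](O)CCl | starting material
4 | ethyl 2-[(2R)-oxiran-2-yl]acetate | CCOC(=O)C[C@@H]1CO1 | intermediate
5 | ethyl (3S)-3-hydroxy-5-methylhex-5-enoate | CCOC(=O)C[C@@H](O)CC(C)=C | intermediate
6 | (2E)-3-methylhexa-2,5-dien-1-yl (3S)-3-hydroxy-5-methylhex-5-enoate | C=CC/C(C)=C/COC(=O)C[C@@H](O)CC(C)=C | intermediate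
7 | (2S,3S)-3-hydroxy-5-methyl-2-[(3S)-3-methylhexa-1,5-dien-3-yl]hex-5-enoic acid | C=CC[C@@](C)(C=C)[C@H](C(=O)O)[C@@H](O)CC(C)=C | intermediate
8 | 4-hydroxybenzoic acid | OC(=O)c1ccc(O)cc1 | starting material
9 | tert-butyldimethylsilyl 4-[(tert-butyldimethylsilyl)oxy]benzoate | CC(C)(C)[Si](C)(C)OC(=O)c1ccc(O[Si](C)(C)C(C)(C)C)cc1 | intermediate
10 | 4-[(tert-butyldimethylsilyl)oxy]benzoyl chloride (formed and used in the flask) | O=C(Cl)c1ccc(O[Si](C)(C)C(C)(C)C)cc1 | intermediate
11 | (2S,3S)-3-({4-[(tert-butyldimethylsilyl)oxy]benzoyl}oxy)-5-methyl-2-[(3S)-3-methylhexa-1,5-dien-3-yl]hex-5-enoic acid | C=CC[C@@](C)(C=C)[C@H](C(=O)O)[C@@H](OC(=O)c1ccc(O[Si](C)(C)C(C)(C)C)cc1)CC(C)=C | intermediate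
12 | (2S,3S)-3-({4-[(tert-butyldimethylsilyl)oxy]benzoyl}oxy)-5-methyl-2-[(3S)-3-methylhexa-1,5-dien-3-yl]hex-5-enoyl chloride (formed and used in the flask) | C=CC[C@@](C)(C=C)[C@H](C(=O)Cl)[C@@H](OC(=O)c1ccc(O[Si](C)(C)C(C)(C)C)cc1)CC(C)=C | intermediate
13 | (4S,5S)-2,7-dimethyl-5-[(3S)-3-methylhexa-1,5-dien-3-yl]-6-oxooct-1-en-4-yl 4-[(tert-butyldimethylsilyl)oxy]benzoate | C=CC[C@@](C)(C=C)[C@H](C(=O)C(C)C)[C@@H](OC(=O)c1ccc(O[Si](C)(C)C(C)(C)C)cc1)CC(C)=C | intermediate
14 | (1S,6S,7S)-6-ethenyl-3,6-dimethyl-7-(2-methylpropanoyl)cyclohept-3-en-1-yl 4-[(tert-butyldimethylsilyl)oxy]benzoate | CC1=CC[C@@](C)(C=C)[C@H](C(=O)C(C)C)[C@@H](OC(=O)c2ccc(O[Si](C)(C)C(C)(C)C)cc2)C1 | intermediate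
15 | (1S,6R,7S)-6-acetyl-3,6-dimethyl-7-(2-methylpropanoyl)cyclohept-3-en-1-yl 4-[(tert-butyldimethylsilyl)oxy]benzoate | CC1=CC[C@@](C)(C(C)=O)[C@H](C(=O)C(C)C)[C@@H](OC(=O)c2ccc(O[Si](C)(C)C(C)(C)C)cc2)C1 | intermediate
16 | (3R,3aS,4S,8aR)-3-hydroxy-6,8a-dimethyl-1-oxo-3-(propan-2-yl)-1,2,3,3a,4,5,8,8a-octahydroazulen-4-yl 4-[(tert-butyldimethylsilyl)oxy]benzoate (present in the flask as its titanium alkoxide) | CC1=CC[C@@]2(C)C(=O)C[C@@](O)(C(C)C)[C@@H]2[C@@H](OC(=O)c3ccc(O[Si](C)(C)C(C)(C)C)cc3)C1 | intermediate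
17 | (1R,3R,3aS,4S,8aR)-1,3-dihydroxy-6,8a-dimethyl-3-(propan-2-yl)-1,2,3,3a,4,5,8,8a-octahydroazulen-4-yl 4-[(tert-butyldimethylsilyl)oxy]benzoate | CC1=CC[C@@]2(C)[C@H](O)C[C@@](O)(C(C)C)[C@@H]2[C@@H](OC(=O)c3ccc(O[Si](C)(C)C(C)(C)C)cc3)C1 | intermediate
18 | (1R,3R,3aS,4S,8aR)-1,3-dihydroxy-6,8a-dimethyl-3-(propan-2-yl)-1,2,3,3a,4,5,8,8a-octahydroazulen-4-yl 4-hydroxybenzoate | CC1=CC[C@@]2(C)[C@H](O)C[C@@](O)(C(C)C)[C@@H]2[C@@H](OC(=O)c2ccc(O)cc2)C1 | target

**Step count and risks**

Total step count: 12. Longest linear sequence: 10 steps (3 to 18 through steps 2, 3, 4, 5, 7, 8, 9, 10, 11, 12); steps 1 and 6 are side branches.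

Steps most likely to fail:

Step 11. The 5-(enolendo) closure may be slow. Lewis-acid-promoted side reactions could then overtake it: ene-type attack of the C6=C7 alkene on the activated isobutyryl group, or enolisation toward C3a with loss of the aroate. Hydride delivery could also lose its facial bias. The fallback sets out from 15 and generates the enolate reductively under neutral conditions. TMSOTf/Et3N (CH2Cl2, −78 °C) should give the terminal silyl enol ether (1S,6R,7S)-3,6-dimethyl-7-(2-methylpropanoyl)-6-{1-[(trimethylsilyl)oxy]ethenyl}cyclohept-3-en-1-yl 4-[(tert-butyldimethylsilyl)oxy]benzoate F1. N-Bromosuccinimide (THF, −78 °C) should convert it into the bromoketone (1S,6R,7S)-6-(2-bromoacetyl)-3,6-dimethyl-7-(2-methylpropanoyl)cyclohept-3-en-1-yl 4-[(tert-butyldimethylsilyl)oxy]benzoate F2. SmI2 (2.2 equiv, THF, −78 °C) should then form the trivalent samarium enolate, whose Reformatsky-type aldol addition gives the hydroxy ketone 16, now isolated. NaBH4 (MeOH, −40 °C) should reduce 16 from the face anti to the angular methyl group, and the fallback comes back to the route at 17.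

Step 5. At the temperature that the quaternary-centre-forming rearrangement needs, the lithium chelate that fixes the enolate geometry and shields one face may loosen, giving poor diastereoselection at C3a/C8a, or the dianion may decompose before it rearranges. The fallback sets out from 6 and uses a protected silyl ketene acetal instead of the chelated dianion. TBSOTf/2,6-lutidine should give the silyl ether (2E)-3-methylhexa-2,5-dien-1-yl (3S)-3-[(tert-butyldimethylsilyl)oxy]-5-methylhex-5-enoate F3. LDA in THF/DMPU at −78 °C followed by TMSCl should give the ketene acetal (1Z,3S)-3-[(tert-butyldimethylsilyl)oxy]-5-methyl-1-{[(2E)-3-methylhexa-2,5-dien-1-yl]oxy}-1-[(trimethylsilyl)oxy]hexa-1,5-diene F4, with the chain cis to OSiMe3 as in the chelate. On warming to 25–60 °C it should rearrange through the same chair to trimethylsilyl (2S,3S)-3-[(tert-butyldimethylsilyl)oxy]-5-methyl-2-[(3S)-3-methylhexa-1,5-dien-3-yl]hex-5-enoate F5. Aqueous work-up should give (2S,3S)-3-[(tert-butyldimethylsilyl)oxy]-5-methyl-2-[(3S)-3-methylhexa-1,5-dien-3-yl]hex-5-enoic acid F6, and HF·pyridine in THF returns the route to 7.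

Step 8. The hindered acid chloride may react slowly, so that deprotonation to a ketene with loss of the β-aroyloxy group, or attack of the Grignard reagent on the aryl ester, competes. The fallback sets out from 11 (through its acid chloride 12) and builds the ketone in two redox stages. LiAlH(OtBu)3 (THF, −78 °C) should give the aldehyde (2S,3S)-5-methyl-2-[(3S)-3-methylhexa-1,5-dien-3-yl]-1-oxohex-5-en-3-yl 4-[(tert-butyldimethylsilyl)oxy]benzoate F7. i-PrMgCl (THF, −78 °C) should add to the aldehyde in preference to the ester and give (4S,5R)-6-hydroxy-2,7-dimethyl-5-[(3S)-3-methylhexa-1,5-dien-3-yl]oct-1-en-4-yl 4-[(tert-butyldimethylsilyl)oxy]benzoate F8 as both C6 epimers. Dess–Martin periodinane (CH2Cl2, NaHCO3) should oxidise both epimers, and the fallback comes back to the route at 13.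

**Further compounds**

F1 | step 11 | (1S,6R,7S)-3,6-dimethyl-7-(2-methylpropanoyl)-6-{1-[(trimethylsilyl)oxy]ethenyl}cyclohept-3-en-1-yl 4-[(tert-butyldimethylsilyl)oxy]benzoate | CC1=CC[C@@](C)(C(=C)O[Si](C)(C)C)[C@H](C(=O)C(C)C)[C@@H](OC(=O)c2ccc(O[Si](C)(C)C(C)(C)C)cc2)C1
F2 | step 11 | (1S,6R,7S)-6-(2-bromoacetyl)-3,6-dimethyl-7-(2-methylpropanoyl)cyclohept-3-en-1-yl 4-[(tert-butyldimethylsilyl)oxy]benzoate | CC1=CC[C@@](C)(C(=O)CBr)[C@H](C(=O)C(C)C)[C@@H](OC(=O)c2ccc(O[Si](C)(C)C(C)(C)C)cc2)C1
F3 | step 5 | (2E)-3-methylhexa-2,5-dien-1-yl (3S)-3-[(tert-butyldimethylsilyl)oxy]-5-methylhex-5-enoate | C=CC/C(C)=C/COC(=O)C[C@@H](O[Si](C)(C)C(C)(C)C)CC(C)=C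
F4 | step 5 | (1Z,3S)-3-[(tert-butyldimethylsilyl)oxy]-5-methyl-1-{[(2E)-3-methylhexa-2,5-dien-1-yl]oxy}-1-[(trimethylsilyl)oxy]hexa-1,5-diene | C=CC/C(C)=C/CO/C(O[Si](C)(C)C)=C/[C@@H](O[Si](C)(C)C(C)(C)C)CC(C)=C
F5 | step 5 | trimethylsilyl (2S,3S)-3-[(tert-butyldimethylsilyl)oxy]-5-methyl-2-[(3S)-3-methylhexa-1,5-dien-3-yl]hex-5-enoate | C=CC[C@@](C)(C=C)[C@H](C(=O)O[Si](C)(C)C)[C@@H](O[Si](C)(C)C(C)(C)C)CC(C)=C
F6 | step 5 | (2S,3S)-3-[(tert-butyldimethylsilyl)oxy]-5-methyl-2-[(3S)-3-methylhexa-1,5-dien-3-yl]hex-5-enoic acid | C=CC[C@@](C)(C=C)[C@H](C(=O)O)[C@@H](O[Si](C)(C)C(C)(C)C)CC(C)=C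
F7 | step 8 | (2S,3S)-5-methyl-2-[(3S)-3-methylhexa-1,5-dien-3-yl]-1-oxohex-5-en-3-yl 4-[(tert-butyldimethylsilyl)oxy]benzoate | C=CC[C@@](C)(C=C)[C@H](C=O)[C@@H](OC(=O)c1ccc(O[Si](C)(C)C(C)(C)C)cc1)CC(C)=C
F8 | step 8 | (4S,5R)-6-hydroxy-2,7-dimethyl-5-[(3S)-3-methylhexa-1,5-dien-3-yl]oct-1-en-4-yl 4-[(tert-butyldimethylsilyl)oxy]benzoate (both C6 epimers) | C=CC[C@@](C)(C=C)[C@H](C(O)C(C)C)[C@@H](OC(=O)c1ccc(O[Si](C)(C)C(C)(C)C)cc1)CC(C)=C
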